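**Retrosynthetic overview**

1. The route rests on the three trans-2,3-diaryl-2,3-dihydrobenzofuran rings (each O1–C2–C3–C3a–C7a). Ring 3 is fused to resorcinol arene G and carries the 3,5-dioxygenated phenyl on C3; ring 2 is central; ring 1 is fused to the styryl-bearing arene A. Each ring is one ring carbon smaller than a 4-aryl-3,4-dihydrocoumarin.
2. Each O1–C2 bond is cut back to a trans-3-bromo-4-aryl lactone (hydroxide ring contraction, lactone carbon expelled as the C2 carboxyl). Each C2–aryl bond is cut back to that carboxylic acid (decarboxylative arylation).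
3. Ring 3 first: coumarin 6, Rh-catalysed asymmetric 4-arylation (sets C3), trans bromolactone 10, contraction to acid 12. Acid 12 keeps a C4 ester on its arene and serves for both ring 3 and ring 1.
4. Ring 2 second: the C4 ester of arene G becomes cinnamate 18; asymmetric 1,4-addition of a 5-bromo-2-oxyphenyl group, lactonisation, bromination, contraction and arylation give bromide 30.
5. Ring 1 last: a second portion of 12 is joined to 30 (C2 of ring 1 to C5 of ring 2); the arene A ester becomes the (E)-styryl group, and the nine benzyl ethers are cleaved at the end.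

Key step: step 6

Remark 1: benzyl ethers replace methyl ethers, because ninefold demethylation with BBr3 would expose the stilbene and the 2-aryl dihydrofurans to HBr, whereas benzyl ethers are cleaved by BCl3/pentamethylbenzene at −78 °C.
Remark 2: in the ring contraction hydroxide is held at two equivalents so that the aryl methyl ester survives; a second free carboxylate would compete in the nickel step that follows, so the key product is carried as the 2-acid 4-methyl ester.
Remark 3: the C2 carboxyl centre of each contraction product becomes a radical in the next step, so only C3 has to stay intact.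
Remark 4: in names, "unit G" is the (2R,3R)-6-(benzyloxy)-3-[3,5-bis(benzyloxy)phenyl]-2-[4-(benzyloxy)phenyl]-2,3-dihydro-1-benzofuran-4-yl group, and "unit B" is the (2R,3R)-2-[4-(benzyloxy)phenyl]-3-(unit G)-2,3-dihydro-1-benzofuran-5-yl group.

**Route**

Step 1
Reactants: 1 methyl 2-bromo-3,5-dimethoxybenzoate; 2 methyl acrylate
Product: 3 methyl (2E)-3-[2,4-dimethoxy-6-(methoxycarbonyl)phenyl]prop-2-enoate
Conditions: Pd2(dba)3 (2 mol %), P(t-Bu)3·HBF4 (8 mol %), Cy2NMe, 1,4-dioxane, 90 °C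
Reagents that add atoms: none
Why: Heck reaction, in which the bulky electron-rich phosphine lets zerovalent palladium insert into the doubly ortho-substituted aryl bromide and acrylate insertion with β-hydride elimination should give the (E)-cinnamate.

Step 2
Reactants: 3 methyl (2E)-3-[2,4-dimethoxy-6-(methoxycarbonyl)phenyl]prop-2-enoate
Product: 5 methyl 7-hydroxy-2-oxo-2H-chromene-5-carboxylate, via (E)-dihydroxy diester 4 (not isolated)
Conditions: BBr3 (3 equiv), CH2Cl2, −78 → 0 °C; H2O work-up; then hν (365 nm), MeCN, rt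
Reagents that add atoms: none
Why: Lewis-acid ether cleavage frees both phenols while the esters should survive at low temperature, and irradiation then turns the (E)-2-hydroxycinnamate into the Z isomer, which lactonises at once (photochemical E→Z isomerisation–lactonisation); keeping the benzoate as its ester avoids conjugate addition of a free peri carboxyl.

Step 3
Reactants: 5 methyl 7-hydroxy-2-oxo-2H-chromene-5-carboxylate
Product: 6 methyl 7-(benzyloxy)-2-oxo-2H-chromene-5-carboxylate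
Conditions: BnBr (1.1 equiv), K2CO3, acetone, 55 °C
Reagents that add atoms: benzyl bromide, BrCc1ccccc1
Why: Williamson O-alkylation of the phenoxide, which installs the phenol protecting group used throughout.

Step 4
Reactants: 6 methyl 7-(benzyloxy)-2-oxo-2H-chromene-5-carboxylate; 7 [3,5-bis(benzyloxy)phenyl]boronic acid
Product: 8 methyl (4R)-7-(benzyloxy)-4-[3,5-bis(benzyloxy)phenyl]-2-oxo-3,4-dihydro-2H-chromene-5-carboxylate
Conditions: Rh(acac)(C2H4)2 (3 mol %), (R)-SEGPHOS (3.3 mol %), 7 (3 equiv), 1,4-dioxane/H2O 10:1, 60 °C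
Reagents that add atoms: none
Why: Hayashi–Miyaura 1,4-addition to a coumarin, in which the aryl–rhodium/(R)-SEGPHOS species is expected to add to the face of C3=C4 that gives (R)-4-arylchroman-2-ones, so the future C3 of rings 3 and 1 is set by catalyst control.

Step 5
Reactants: 8 methyl (4R)-7-(benzyloxy)-4-[3,5-bis(benzyloxy)phenyl]-2-oxo-3,4-dihydro-2H-chromene-5-carboxylate
Product: 10 methyl (3S,4R)-7-(benzyloxy)-4-[3,5-bis(benzyloxy)phenyl]-3-bromo-2-oxo-3,4-dihydro-2H-chromene-5-carboxylate, via lithium enolate 9 (not isolated)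
Conditions: LiN(SiMe3)2 (1.05 equiv), THF, −78 °C; transfer into NBS (1.05 equiv), THF, −78 °C; AcOH quench
Reagents that add atoms: N-bromosuccinimide, O=C1CCC(=O)N1Br
Why: electrophilic α-bromination of a lactone enolate, in which the pseudo-axial C4 aryl group (pushed there by the peri ester) blocks one face so that bromine should enter anti to it and give the trans bromolactone.

Step 6
Reactants: 10 methyl (3S,4R)-7-(benzyloxy)-4-[3,5-bis(benzyloxy)phenyl]-3-bromo-2-oxo-3,4-dihydro-2H-chromene-5-carboxylate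
Product: 12 (2R,3R)-6-(benzyloxy)-3-[3,5-bis(benzyloxy)phenyl]-4-(methoxycarbonyl)-2,3-dihydro-1-benzofuran-2-carboxylic acid, via ring-opened bromo carboxylate phenoxide 11 (not isolated)
Conditions: KOH (2.05 equiv, 0.5 M aq), THF, 0 °C → rt; then 1 M HCl to pH 3
Reagents that add atoms: potassium hydroxide, [K+].[OH-]
Why: Hydroxide adds to the aryl lactone carbonyl of 10, the ring opens to the phenol and α-bromo carboxylate, and the second equivalent gives phenoxide 11, whose oxygen displaces bromide from the rear to form the O1–C2 bond of ring 3. The closest known reaction type is the Perkin ring contraction of 3-halocoumarins and 3-halo-3,4-dihydrocoumarins to benzofuran-2-carboxylic acids. Ring 3 closes in the 5-exo-tet mode, and the former lactone carbon is left as the exocyclic C2 carboxyl. C2 is set by stereospecific inversion of the (3S)-bromide, so the trans bromolactone should give the 2,3-trans acid, while C3 is carried unchanged from the catalyst-controlled step 4. The step needs substitution to outrun elimination to the achiral coumarin, and the lactone to be opened without saponifying the aryl methyl ester. In the lactone the trans substituents are diaxial, so H4 is gauche to bromine and no anti-periplanar E2 is open before ring opening; the carboxylate no longer enolises; and both equivalents of hydroxide are consumed by the far more electrophilic lactone and by the phenol.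

Step 7
Reactants: 12 (2R,3R)-6-(benzyloxy)-3-[3,5-bis(benzyloxy)phenyl]-4-(methoxycarbonyl)-2,3-dihydro-1-benzofuran-2-carboxylic acid; 13 1-(benzyloxy)-4-iodobenzene
Product: 14 methyl (2R,3R)-6-(benzyloxy)-3-[3,5-bis(benzyloxy)phenyl]-2-[4-(benzyloxy)phenyl]-2,3-dihydro-1-benzofuran-4-carboxylate
Conditions: Ir[dF(CF3)ppy]2(dtbbpy)PF6 (2 mol %), NiCl2·DME (10 mol %), dtbbpy (15 mol %), Cs2CO3 (1.5 equiv), 13 (2 equiv), DMF, blue LEDs (450 nm), rt
Reagents that add atoms: none
Why: metallaphotoredox decarboxylative arylation, in which the carboxylate is oxidised by the excited photocatalyst, loses CO2, and the α-oxy radical at C2 is captured by the aryl–nickel species from 13, the new aryl group being expected to end up anti to the C3 aryl group (substrate control, trans).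

Step 8
Reactants: 14 methyl (2R,3R)-6-(benzyloxy)-3-[3,5-bis(benzyloxy)phenyl]-2-[4-(benzyloxy)phenyl]-2,3-dihydro-1-benzofuran-4-carboxylate
Product: 15 (unit G)methanol
Conditions: i-Bu2AlH (3 equiv), CH2Cl2, −78 → 0 °C; aq. potassium sodium tartrate
Reagents that add atoms: none
Why: hydride reduction of the aryl ester to the benzylic alcohol, with ethers and the dihydrofuran inert to i-Bu2AlH.

Step 9
Reactants: 15 (unit G)methanol; 16 methyl (triphenylphosphoranylidene)acetate
Product: 18 methyl (2E)-3-(unit G)prop-2-enoate, via aldehyde 17 (not isolated)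
Conditions: MnO2 (15 equiv), 16 (1.3 equiv), CH2Cl2, 40 °C
Reagents that add atoms: none
Why: tandem oxidation–Wittig reaction, in which MnO2 oxidises the benzylic alcohol to the aldehyde and the stabilised ylide traps it in the same flask to give the (E)-cinnamate.

Step 10
Reactants: 19 4-bromo-2-iodophenol
Product: 20 4-bromo-2-iodo-1-(methoxymethoxy)benzene
Conditions: MOMCl (1.3 equiv), i-Pr2NEt, CH2Cl2, 0 °C → rt
Reagents that add atoms: chloromethyl methyl ether, COCCl
Why: O-alkylation to the MOM acetal, a phenol mask that is orthogonal to benzyl ethers and stable to the organometallic steps.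

Step 11
Reactants: 20 4-bromo-2-iodo-1-(methoxymethoxy)benzene
Product: 22 [5-bromo-2-(methoxymethoxy)phenyl]boronic acid, via aryl Grignard reagent 21 (not isolated)
Conditions: i-PrMgCl·LiCl (1.05 equiv), THF, −40 °C; B(OMe)3 (2 equiv), −40 → 0 °C; aq. HCl to pH 5
Reagents that add atoms: trimethyl borate, COB(OC)OC; water, O
Why: iodine–magnesium exchange is far faster at C–I than at C–Br and is helped by the ortho acetal oxygen, and borylation of the Grignard reagent with hydrolysis gives the boronic acid.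

Step 12
Reactants: 18 methyl (2E)-3-(unit G)prop-2-enoate; 22 [5-bromo-2-(methoxymethoxy)phenyl]boronic acid
Product: 23 methyl (3R)-3-[5-bromo-2-(methoxymethoxy)phenyl]-3-(unit G)propanoate
Conditions: [RhCl(C2H4)2]2 (2.5 mol %), (1R,4R)-2,5-diphenylbicyclo[2.2.2]octa-2,5-diene (5.5 mol %), 22 (3 equiv), KOH (0.2 equiv), 1,4-dioxane/H2O 10:1, 40 °C
Reagents that add atoms: none
Why: Hayashi–Miyaura 1,4-addition to a β-aryl acrylate with a chiral diene–rhodium catalyst, the ligand being expected (by analogy with cyclic enones and (E)-enoates) to deliver the aryl group to the re face of C3 of the enoate, which sets the future C3 of ring 2 as (R) by catalyst control.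

Step 13
Reactants: 23 methyl (3R)-3-[5-bromo-2-(methoxymethoxy)phenyl]-3-(unit G)propanoate
Product: 25 (4R)-6-bromo-4-(unit G)-3,4-dihydro-2H-chromen-2-one, via phenol ester 24 (not isolated)
Conditions: HCl (1.25 M in MeOH), CH2Cl2, 0 °C → rt; evaporate; PPTS (10 mol %), toluene, 5 Å MS, 80 °C
Reagents that add atoms: none
Why: acidic methanolysis removes the MOM acetal, and the freed phenol lactonises onto the methyl ester under mild acid catalysis (transesterification driven by removal of methanol).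

Step 14
Reactants: 25 (4R)-6-bromo-4-(unit G)-3,4-dihydro-2H-chromen-2-one
Product: 27 (3S,4R)-3,6-dibromo-4-(unit G)-3,4-dihydro-2H-chromen-2-one, via lithium enolate 26 (not isolated)
Conditions: LiN(SiMe3)2 (1.05 equiv), THF, −78 °C; transfer into NBS (1.05 equiv), THF, −78 °C; AcOH quench
Reagents that add atoms: N-bromosuccinimide, O=C1CCC(=O)N1Br
Why: α-bromination of the lactone enolate as in step 5, with the large C4 substituent directing bromine to the opposite face to give the trans bromolactone.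

Step 15
Reactants: 27 (3S,4R)-3,6-dibromo-4-(unit G)-3,4-dihydro-2H-chromen-2-one
Product: 29 (2R,3R)-5-bromo-3-(unit G)-2,3-dihydro-1-benzofuran-2-carboxylic acid, via ring-opened bromo carboxylate phenoxide 28 (not isolated)
Conditions: KOH (3 equiv, aq), THF, 0 °C → rt; then 1 M HCl
Reagents that add atoms: potassium hydroxide, [K+].[OH-]
Why: the same Perkin-type ring contraction as in step 6, lactone opening followed by 5-exo-tet displacement of the alkyl bromide by the phenoxide with inversion, closes ring 2 as the 2,3-trans acid, while the aryl bromide is inert to hydroxide.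

Step 16
Reactants: 29 (2R,3R)-5-bromo-3-(unit G)-2,3-dihydro-1-benzofuran-2-carboxylic acid; 13 1-(benzyloxy)-4-iodobenzene
Product: 30 (2R,3R)-5-bromo-2-[4-(benzyloxy)phenyl]-3-(unit G)-2,3-dihydro-1-benzofuran
Conditions: Ir[dF(CF3)ppy]2(dtbbpy)PF6 (2 mol %), NiCl2·DME (10 mol %), dtbbpy (15 mol %), Cs2CO3 (1.5 equiv), 13 (3 equiv), DMF, blue LEDs (450 nm), rt
Reagents that add atoms: none
Why: metallaphotoredox decarboxylative arylation as in step 7, where zerovalent nickel should insert into the aryl iodide 13 (used in excess) much faster than into the aryl bromide of 29 and the aryl group should enter trans to the C3 substituent.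

Step 17
Reactants: 30 (2R,3R)-5-bromo-2-[4-(benzyloxy)phenyl]-3-(unit G)-2,3-dihydro-1-benzofuran; 12 (2R,3R)-6-(benzyloxy)-3-[3,5-bis(benzyloxy)phenyl]-4-(methoxycarbonyl)-2,3-dihydro-1-benzofuran-2-carboxylic acid
Product: 31 methyl (2R,3R)-6-(benzyloxy)-3-[3,5-bis(benzyloxy)phenyl]-2-(unit B)-2,3-dihydro-1-benzofuran-4-carboxylate
Conditions: Ir[dF(CF3)ppy]2(dtbbpy)PF6 (2 mol %), NiCl2·DME (10 mol %), dtbbpy (15 mol %), Cs2CO3 (2 equiv), 12 (1.5 equiv), DMF, blue LEDs (450 nm), rt
Reagents that add atoms: none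
Why: metallaphotoredox decarboxylative arylation joins the two halves, the α-oxy radical from 12 coupling with the aryl–nickel species from bromide 30 to form the bond between C2 of ring 1 and C5 of ring 2, trans to the C3 aryl group of ring 1 by substrate control.

Step 18
Reactants: 31 methyl (2R,3R)-6-(benzyloxy)-3-[3,5-bis(benzyloxy)phenyl]-2-(unit B)-2,3-dihydro-1-benzofuran-4-carboxylate
Product: 32 {(2R,3R)-6-(benzyloxy)-3-[3,5-bis(benzyloxy)phenyl]-2-(unit B)-2,3-dihydro-1-benzofuran-4-yl}methanol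
Conditions: i-Bu2AlH (3 equiv), CH2Cl2, −78 → 0 °C; aq. potassium sodium tartrate
Reagents that add atoms: none
Why: hydride reduction of the only ester in the molecule to the benzylic alcohol.

Step 19
Reactants: 32 {(2R,3R)-6-(benzyloxy)-3-[3,5-bis(benzyloxy)phenyl]-2-(unit B)-2,3-dihydro-1-benzofuran-4-yl}methanol
Product: 33 (2R,3R)-6-(benzyloxy)-3-[3,5-bis(benzyloxy)phenyl]-2-(unit B)-2,3-dihydro-1-benzofuran-4-carbaldehyde
Conditions: MnO2 (15 equiv), CH2Cl2, rt
Reagents that add atoms: none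
Why: MnO2 oxidation of a benzylic alcohol stops at the aldehyde and leaves the ethers untouched.

Step 20
Reactants: 34 1-(benzyloxy)-4-(chloromethyl)benzene; 35 triethyl phosphite
Product: 36 diethyl {[4-(benzyloxy)phenyl]methyl}phosphonate
Conditions: neat, 140 °C
Reagents that add atoms: none
Why: Michaelis–Arbuzov reaction of a benzylic chloride with P(OEt)3.

Step 21
Reactants: 33 (2R,3R)-6-(benzyloxy)-3-[3,5-bis(benzyloxy)phenyl]-2-(unit B)-2,3-dihydro-1-benzofuran-4-carbaldehyde; 36 diethyl {[4-(benzyloxy)phenyl]methyl}phosphonate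
Product: 37 nona-O-benzyl ether of the target, (2R,3R)-6-(benzyloxy)-3-[3,5-bis(benzyloxy)phenyl]-4-{(E)-2-[4-(benzyloxy)phenyl]ethenyl}-2-(unit B)-2,3-dihydro-1-benzofuran
Conditions: KOt-Bu (1.3 equiv), 36 (1.3 equiv), THF, 0 °C → rt
Reagents that add atoms: none
Why: Horner–Wadsworth–Emmons olefination with a benzylphosphonate anion should give the (E)-stilbene selectively, and no stereocentre is acidic enough to be touched.

Step 22
Reactants: 37 nona-O-benzyl ether of the target
Product: 38 CNP0184803.1, the free nonaphenol with all six stereocentres R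
Conditions: BCl3 (1 M in CH2Cl2, 30 equiv), pentamethylbenzene (30 equiv), CH2Cl2, −78 °C; MeOH quench at −78 °C, then H2O
Reagents that add atoms: none
Why: Lewis-acid debenzylation, in which BCl3 ionises the aryl benzyl ethers at low temperature and pentamethylbenzene traps the benzyl cations, so the nine phenols should be freed without protic acid acting on the stilbene or the dihydrofurans.

**Compound list**

1 | methyl 2-bromo-3,5-dimethoxybenzoate | COC(=O)c1cc(OC)cc(OC)c1Br | starting material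
2 | methyl acrylate | C=CC(=O)OC | starting material
3 | methyl (2E)-3-[2,4-dimethoxy-6-(methoxycarbonyl)phenyl]prop-2-enoate | COC(=O)/C=C/c1c(OC)cc(OC)cc1C(=O)OC | intermediate
4 | methyl (2E)-3-[2,4-dihydroxy-6-(methoxycarbonyl)phenyl]prop-2-enoate (not isolated) | COC(=O)/C=C/c1c(O)cc(O)cc1C(=O)OC | intermediate
5 | methyl 7-hydroxy-2-oxo-2H-chromene-5-carboxylate | COC(=O)c1cc(O)cc2oc(=O)ccc12 | intermediate
6 | methyl 7-(benzyloxy)-2-oxo-2H-chromene-5-carboxylate | COC(=O)c1cc(OCc2ccccc2)cc2oc(=O)ccc12 | intermediate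
7 | [3,5-bis(benzyloxy)phenyl]boronic acid | OB(O)c1cc(OCc2ccccc2)cc(OCc2ccccc2)c1 | starting material
8 | methyl (4R)-7-(benzyloxy)-4-[3,5-bis(benzyloxy)phenyl]-2-oxo-3,4-dihydro-2H-chromene-5-carboxylate | COC(=O)c1cc(OCc2ccccc2)cc2c1[C@@H](c1cc(OCc3ccccc3)cc(OCc3ccccc3)c1)CC(=O)O2 | intermediate
9 | lithium enolate of 8 (not isolated) | COC(=O)c1cc(OCc2ccccc2)cc2c1[C@@H](c1cc(OCc3ccccc3)cc(OCc3ccccc3)c1)C=C([O-])O2.[Li+] | intermediate
10 | methyl (3S,4R)-7-(benzyloxy)-4-[3,5-bis(benzyloxy)phenyl]-3-bromo-2-oxo-3,4-dihydro-2H-chromene-5-carboxylate (trans) | COC(=O)c1cc(OCc2ccccc2)cc2c1[C@@H](c1cc(OCc3ccccc3)cc(OCc3ccccc3)c1)[C@H](Br)C(=O)O2 | intermediate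
11 | dipotassium (2S,3R)-3-[4-(benzyloxy)-2-(methoxycarbonyl)-6-oxidophenyl]-3-[3,5-bis(benzyloxy)phenyl]-2-bromopropanoate (not isolated) | COC(=O)c1cc(OCc2ccccc2)cc([O-])c1[C@@H](c1cc(OCc3ccccc3)cc(OCc3ccccc3)c1)[C@H](Br)C(=O)[O-].[K+].[K+] | intermediate
12 | (2R,3R)-6-(benzyloxy)-3-[3,5-bis(benzyloxy)phenyl]-4-(methoxycarbonyl)-2,3-dihydro-1-benzofuran-2-carboxylic acid (2,3-trans) | COC(=O)c1cc(OCc2ccccc2)cc2c1[C@@H](c1cc(OCc3ccccc3)cc(OCc3ccccc3)c1)[C@H](C(=O)O)O2 | intermediate
13 | 1-(benzyloxy)-4-iodobenzene | Ic1ccc(OCc2ccccc2)cc1 | starting material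
14 | methyl (2R,3R)-6-(benzyloxy)-3-[3,5-bis(benzyloxy)phenyl]-2-[4-(benzyloxy)phenyl]-2,3-dihydro-1-benzofuran-4-carboxylate | COC(=O)c1cc(OCc2ccccc2)cc2c1[C@@H](c1cc(OCc3ccccc3)cc(OCc3ccccc3)c1)[C@H](c1ccc(OCc3ccccc3)cc1)O2 | intermediate
15 | (unit G)methanol | OCc1cc(OCc2ccccc2)cc2c1[C@@H](c1cc(OCc3ccccc3)cc(OCc3ccccc3)c1)[C@H](c1ccc(OCc3ccccc3)cc1)O2 | intermediate
16 | methyl (triphenylphosphoranylidene)acetate | COC(=O)C=P(c1ccccc1)(c1ccccc1)c1ccccc1 | starting material
17 | unit G carbaldehyde (not isolated) | O=Cc1cc(OCc2ccccc2)cc2c1[C@@H](c1cc(OCc3ccccc3)cc(OCc3ccccc3)c1)[C@H](c1ccc(OCc3ccccc3)cc1)O2 | intermediate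
18 | methyl (2E)-3-(unit G)prop-2-enoate | COC(=O)/C=C/c1cc(OCc2ccccc2)cc2c1[C@@H](c1cc(OCc3ccccc3)cc(OCc3ccccc3)c1)[C@H](c1ccc(OCc3ccccc3)cc1)O2 | intermediate
19 | 4-bromo-2-iodophenol | Oc1ccc(Br)cc1I | starting material
20 | 4-bromo-2-iodo-1-(methoxymethoxy)benzene | COCOc1ccc(Br)cc1I | intermediate
21 | [5-bromo-2-(methoxymethoxy)phenyl]magnesium chloride (not isolated) | COCOc1ccc(Br)cc1[Mg]Cl | intermediate
22 | [5-bromo-2-(methoxymethoxy)phenyl]boronic acid | COCOc1ccc(Br)cc1B(O)O | intermediate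
23 | methyl (3R)-3-[5-bromo-2-(methoxymethoxy)phenyl]-3-(unit G)propanoate | COCOc1ccc(Br)cc1[C@H](CC(=O)OC)c1cc(OCc2ccccc2)cc2c1[C@@H](c1cc(OCc3ccccc3)cc(OCc3ccccc3)c1)[C@H](c1ccc(OCc3ccccc3)cc1)O2 | intermediate
24 | methyl (3R)-3-(5-bromo-2-hydroxyphenyl)-3-(unit G)propanoate (not isolated) | Oc1ccc(Br)cc1[C@H](CC(=O)OC)c1cc(OCc2ccccc2)cc2c1[C@@H](c1cc(OCc3ccccc3)cc(OCc3ccccc3)c1)[C@H](c1ccc(OCc3ccccc3)cc1)O2 | intermediate
25 | (4R)-6-bromo-4-(unit G)-3,4-dihydro-2H-chromen-2-one | Brc1ccc2c(c1)[C@@H](c1cc(OCc3ccccc3)cc3c1[C@@H](c1cc(OCc4ccccc4)cc(OCc4ccccc4)c1)[C@H](c1ccc(OCc4ccccc4)cc1)O3)CC(=O)O2 | intermediate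
26 | lithium enolate of 25 (not isolated) | Brc1ccc2c(c1)[C@@H](c1cc(OCc3ccccc3)cc3c1[C@@H](c1cc(OCc4ccccc4)cc(OCc4ccccc4)c1)[C@H](c1ccc(OCc4ccccc4)cc1)O3)C=C([O-])O2.[Li+] | intermediate
27 | (3S,4R)-3,6-dibromo-4-(unit G)-3,4-dihydro-2H-chromen-2-one (trans) | Brc1ccc2c(c1)[C@@H](c1cc(OCc3ccccc3)cc3c1[C@@H](c1cc(OCc4ccccc4)cc(OCc4ccccc4)c1)[C@H](c1ccc(OCc4ccccc4)cc1)O3)[C@H](Br)C(=O)O2 | intermediate
28 | dipotassium (2S,3R)-2-bromo-3-(5-bromo-2-oxidophenyl)-3-(unit G)propanoate (not isolated) | [O-]c1ccc(Br)cc1[C@@H](c1cc(OCc3ccccc3)cc3c1[C@@H](c1cc(OCc4ccccc4)cc(OCc4ccccc4)c1)[C@H](c1ccc(OCc4ccccc4)cc1)O3)[C@H](Br)C(=O)[O-].[K+].[K+] | intermediate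
29 | (2R,3R)-5-bromo-3-(unit G)-2,3-dihydro-1-benzofuran-2-carboxylic acid | Brc1ccc2c(c1)[C@@H](c1cc(OCc3ccccc3)cc3c1[C@@H](c1cc(OCc4ccccc4)cc(OCc4ccccc4)c1)[C@H](c1ccc(OCc4ccccc4)cc1)O3)[C@H](C(=O)O)O2 | intermediate
30 | (2R,3R)-5-bromo-2-[4-(benzyloxy)phenyl]-3-(unit G)-2,3-dihydro-1-benzofuran | Brc1ccc2c(c1)[C@@H](c1cc(OCc3ccccc3)cc3c1[C@@H](c1cc(OCc4ccccc4)cc(OCc4ccccc4)c1)[C@H](c1ccc(OCc4ccccc4)cc1)O3)[C@H](c1ccc(OCc3ccccc3)cc1)O2 | intermediate
31 | methyl (2R,3R)-6-(benzyloxy)-3-[3,5-bis(benzyloxy)phenyl]-2-(unit B)-2,3-dihydro-1-benzofuran-4-carboxylate | COC(=O)c1cc(OCc2ccccc2)cc2c1[C@@H](c1cc(OCc3ccccc3)cc(OCc3ccccc3)c1)[C@H](c1ccc3c(c1)[C@@H](c1cc(OCc4ccccc4)cc4c1[C@@H](c1cc(OCc5ccccc5)cc(OCc5ccccc5)c1)[C@H](c1ccc(OCc5ccccc5)cc1)O4)[C@H](c1ccc(OCc4ccccc4)cc1)O3)O2 | intermediate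
32 | {(2R,3R)-6-(benzyloxy)-3-[3,5-bis(benzyloxy)phenyl]-2-(unit B)-2,3-dihydro-1-benzofuran-4-yl}methanol | OCc1cc(OCc2ccccc2)cc2c1[C@@H](c1cc(OCc3ccccc3)cc(OCc3ccccc3)c1)[C@H](c1ccc3c(c1)[C@@H](c1cc(OCc4ccccc4)cc4c1[C@@H](c1cc(OCc5ccccc5)cc(OCc5ccccc5)c1)[C@H](c1ccc(OCc5ccccc5)cc1)O4)[C@H](c1ccc(OCc4ccccc4)cc1)O3)O2 | intermediate
33 | (2R,3R)-6-(benzyloxy)-3-[3,5-bis(benzyloxy)phenyl]-2-(unit B)-2,3-dihydro-1-benzofuran-4-carbaldehyde | O=Cc1cc(OCc2ccccc2)cc2c1[C@@H](c1cc(OCc3ccccc3)cc(OCc3ccccc3)c1)[C@H](c1ccc3c(c1)[C@@H](c1cc(OCc4ccccc4)cc4c1[C@@H](c1cc(OCc5ccccc5)cc(OCc5ccccc5)c1)[C@H](c1ccc(OCc5ccccc5)cc1)O4)[C@H](c1ccc(OCc4ccccc4)cc1)O3)O2 | intermediate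
34 | 1-(benzyloxy)-4-(chloromethyl)benzene | ClCc1ccc(OCc2ccccc2)cc1 | starting material
35 | triethyl phosphite | CCOP(OCC)OCC | starting material
36 | diethyl {[4-(benzyloxy)phenyl]methyl}phosphonate | CCOP(=O)(Cc1ccc(OCc2ccccc2)cc1)OCC | intermediate
37 | nona-O-benzyl ether of the target | c1ccccc1COc1ccc(/C=C/c2cc(OCc3ccccc3)cc3c2[C@@H](c2cc(OCc4ccccc4)cc(OCc4ccccc4)c2)[C@H](c2ccc4c(c2)[C@@H](c2cc(OCc5ccccc5)cc5c2[C@@H](c2cc(OCc6ccccc6)cc(OCc6ccccc6)c2)[C@H](c2ccc(OCc6ccccc6)cc2)O5)[C@H](c2ccc(OCc5ccccc5)cc2)O4)O3)cc1 | intermediate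
38 | CNP0184803.1 | Oc1ccc(/C=C/c2cc(O)cc3c2[C@@H](c2cc(O)cc(O)c2)[C@H](c2ccc4c(c2)[C@@H](c2cc(O)cc5c2[C@@H](c2cc(O)cc(O)c2)[C@H](c2ccc(O)cc2)O5)[C@H](c2ccc(O)cc2)O4)O3)cc1 | target

**Totals**

Total step count: 22. Longest linear sequence: 19 steps (steps 1–9, 12–19, 21, 22); steps 10, 11 and 20 make side reagents, and acid 12 is used twice.

**Three steps most likely to fail**

Step 12. Carbometalation of the twisted, ortho-flanked β-aryl acrylate 18 may be so slow that protodeboronation of 22 wins. The resident stereocentres of ring 3 may also oppose the ligand and erode facial selectivity.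

Step 17. Insertion of nickel into the electron-rich, bulky bromide 30 may be slow, so the α-oxy radical from 12 would be lost by reduction or by oxidation and aromatisation to the benzofuran. The aryl group may also enter with poor trans selectivity. The fallback reverses the polarity; it sets out from 30 and 12 and returns at 31. Bromine–lithium exchange on 30 (t-BuLi, THF, −78 °C) and ZnCl2 should give the arylzinc chloride F2. Acid 12 is converted with N-hydroxyphthalimide, DIC and catalytic DMAP into the redox-active N-acyloxyphthalimide F1. Thermal coupling of the two (NiCl2·DME, dtbbpy, THF/DMF, rt; decarboxylative Negishi arylation of a redox-active ester) should give 31 without light.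

Step 22. While nine ethers are cleaved, the Lewis acid may activate the electron-rich stilbene beside the 3,5-dioxygenated aryl ring of ring 1, leading to cyclisation onto that ring or E/Z scrambling. The fallback removes the benzyl groups before the stilbene exists; it sets out from aldehyde 33 and returns at target 38. BCl3/pentamethylbenzene (CH2Cl2, −78 °C) should give the octaphenol aldehyde F3. TBSCl and imidazole (DMF) should give the octakis-silyl ether aldehyde F4. Olefination with the silyl-protected benzylphosphonate F5 (from commercial diethyl (4-hydroxybenzyl)phosphonate and TBSCl) and KN(SiMe3)2 in THF should give the nonakis-silyl (E)-stilbene F6. Bu4NF buffered with AcOH then gives 38 under non-acidic conditions.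

**Further compounds**

F1 | step 17 | 2-(1,3-dioxoisoindolin-2-yl) 4-methyl (2R,3R)-6-(benzyloxy)-3-[3,5-bis(benzyloxy)phenyl]-2,3-dihydro-1-benzofuran-2,4-dicarboxylate | COC(=O)c1cc(OCc2ccccc2)cc2c1[C@@H](c1cc(OCc3ccccc3)cc(OCc3ccccc3)c1)[C@H](C(=O)ON1C(=O)c3ccccc3C1=O)O2
F2 | step 17 | (unit B)zinc chloride | Cl[Zn]c1ccc2c(c1)[C@@H](c1cc(OCc3ccccc3)cc3c1[C@@H](c1cc(OCc4ccccc4)cc(OCc4ccccc4)c1)[C@H](c1ccc(OCc4ccccc4)cc1)O3)[C@H](c1ccc(OCc3ccccc3)cc1)O2
F3 | step 22 | octaphenol aldehyde (33 without its eight benzyl groups) | O=Cc1cc(O)cc2c1[C@@H](c1cc(O)cc(O)c1)[C@H](c1ccc3c(c1)[C@@H](c1cc(O)cc4c1[C@@H](c1cc(O)cc(O)c1)[C@H](c1ccc(O)cc1)O4)[C@H](c1ccc(O)cc1)O3)O2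
F4 | step 22 | octakis(tert-butyldimethylsilyl) ether of F3 | O=Cc1cc(O[Si](C)(C)C(C)(C)C)cc2c1[C@@H](c1cc(O[Si](C)(C)C(C)(C)C)cc(O[Si](C)(C)C(C)(C)C)c1)[C@H](c1ccc3c(c1)[C@@H](c1cc(O[Si](C)(C)C(C)(C)C)cc4c1[C@@H](c1cc(O[Si](C)(C)C(C)(C)C)cc(O[Si](C)(C)C(C)(C)C)c1)[C@H](c1ccc(O[Si](C)(C)C(C)(C)C)cc1)O4)[C@H](c1ccc(O[Si](C)(C)C(C)(C)C)cc1)O3)O2
F5 | step 22 | diethyl {[4-(tert-butyldimethylsilyloxy)phenyl]methyl}phosphonate | CCOP(=O)(Cc1ccc(O[Si](C)(C)C(C)(C)C)cc1)OCC
F6 | step 22 | nonakis(tert-butyldimethylsilyl) ether of 38 | CC(C)(C)[Si](C)(C)Oc1ccc(/C=C/c2cc(O[Si](C)(C)C(C)(C)C)cc3c2[C@@H](c2cc(O[Si](C)(C)C(C)(C)C)cc(O[Si](C)(C)C(C)(C)C)c2)[C@H](c2ccc4c(c2)[C@@H](c2cc(O[Si](C)(C)C(C)(C)C)cc5c2[C@@H](c2cc(O[Si](C)(C)C(C)(C)C)cc(O[Si](C)(C)C(C)(C)C)c2)[C@H](c2ccc(O[Si](C)(C)C(C)(C)C)cc2)O5)[C@H](c2ccc(O[Si](C)(C)C(C)(C)C)cc2)O4)O3)cc1
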